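Numbering: 1-benzoxepine locants (O1, C2–C5, C5a, C6–C9, C9a); C1′ is the bromomethyl carbon, ring A the bromocyclohexane, ring B the oxepene.
Cuts: first C1′–Br and C3–CH3 (back to an oxepan-3-one), then O1–C2 together with C2–C1′, then C2–C3 and O1–allyl, then C7–Br, C6–C5a and C9a–O1 of ring A, and last C4–C5.
Enabling feature: in ring B, C2 stands between the ether oxygen O1 and the sp2 carbon C3 and bears the one-carbon arm C1′. This is the pattern of a 2-substituted oxepan-3-one, which an allyl oxonium ylide delivers by [2,3]-shift.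
Forward order: the chain is joined at C4–C5, and ring A closes by bromonium-induced cyclisation with a sacrificial δ-lactone holding O1. The lactone is opened, O1 allylated, C2 added and diazotised, and ring B closes at O1–C2. The allyl group is then cut back to C1′, C3 is methylated and C1′ brominated.
Stereochemistry: C7 comes from catalyst-controlled bromine delivery. C5a and C9a are relayed from C7 by chair-like anti addition across the E-alkene. C2 comes from suprafacial allyl transfer from the oxonium oxygen, on the face of the C9a methyl.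
Key step: step 7

Assumption: the (R)-BINOL-derived catalyst is taken to be the antipode that delivers bromine to the alkene face leading to the 7S bromide; if the sense is the opposite, the (S)-catalyst is used and nothing else changes.

Step 1
Reactants: 1 geranyl bromide; 2 tert-butyl acetate
Product: 3 tert-butyl (4E)-5,9-dimethyldeca-4,8-dienoate
Conditions: 2, LiN(iPr)2, THF, −78 °C; then 1, −78 °C → rt
Reagents that add atoms: none
Why: SN2 alkylation of a lithium ester enolate by a primary allylic bromide forms C4–C5; the tert-butyl group suppresses Claisen self-condensation and the E-alkene is untouched.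

Step 2
Reactants: 3 tert-butyl (4E)-5,9-dimethyldeca-4,8-dienoate
Product: 4 (4aS,6S,8aS)-6-bromo-5,5,8a-trimethyloctahydro-2H-chromen-2-one (trans-fused bromolactone)
Conditions: DBDMH, (R)-3,3′-diaryl-BINOL-derived thiophosphoramide (10 mol %), toluene–CH2Cl2, −78 °C
Reagents that add atoms: 1,3-dibromo-5,5-dimethylhydantoin (DBDMH), CC1(C)C(=O)N(Br)C(=O)N1Br
Why: Proposed new method: the thiophosphoryl sulfur of the chiral catalyst should take Br+ from DBDMH and pass it to one face of the more exposed terminal alkene; the bromiranium ion is opened at its CMe2 end by the E-configured C5a=C9a alkene through a chair-like transition state, the C9a cation is captured by the ester carbonyl oxygen and isobutene is lost, so two anti additions place Br, C5 and O1 equatorial and relay C7 into C5a and C9a (trans fusion); the closest known reaction type is the catalytic enantioselective bromonium-induced polyene cyclisation of geranyl arenes and geranyl phenols, whereas carboxyl-terminated bromocyclisation of such dienes is known in racemic form only, and the ester is preferred to the free acid because it cannot form an acyl hypobromite and is less prone to lactonise directly onto the inner alkene.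

Step 3
Reactants: 4 (4aS,6S,8aS)-6-bromo-5,5,8a-trimethyloctahydro-2H-chromen-2-one
Product: 5 3-[(1S,3S,6S)-3-bromo-6-hydroxy-2,2,6-trimethylcyclohexyl]-1-(morpholin-4-yl)propan-1-one
Conditions: morpholine, AlMe3, CH2Cl2, 0 °C → rt; aq. potassium sodium tartrate
Reagents that add atoms: morpholine, C1COCCN1
Why: Aluminium amide aminolysis of a lactone (Weinreb-type) breaks only the acyl–oxygen bond, so C9a keeps its configuration, and the tertiary amide should not close back under base because expulsion of morpholide by an alkoxide is strongly uphill.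

Step 4
Reactants: 5 3-[(1S,3S,6S)-3-bromo-6-hydroxy-2,2,6-trimethylcyclohexyl]-1-(morpholin-4-yl)propan-1-one; 6 allyl bromide
Product: 7 3-[(1S,3S,6S)-6-(allyloxy)-3-bromo-2,2,6-trimethylcyclohexyl]-1-(morpholin-4-yl)propan-1-one
Conditions: KH, THF, 0 °C; 6, Bu4NI (cat.), 0 °C → rt
Reagents that add atoms: none
Why: Williamson etherification of a tertiary potassium alkoxide with a very reactive allylic halide under iodide catalysis; the equatorial C7 bromide has no antiperiplanar hydrogen for E2 and its neopentyl position slows substitution.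

Step 5
Reactants: 7 3-[(1S,3S,6S)-6-(allyloxy)-3-bromo-2,2,6-trimethylcyclohexyl]-1-(morpholin-4-yl)propan-1-one
Product: 8 4-[(1S,3S,6S)-6-(allyloxy)-3-bromo-2,2,6-trimethylcyclohexyl]butan-2-one
Conditions: MeMgBr, THF, 0 °C → rt; aq. NH4Cl
Reagents that add atoms: methylmagnesium bromide, C[Mg]Br
Why: Acyl substitution of a morpholine amide by a Grignard reagent stops at the ketone because the tetrahedral magnesium adduct persists until the quench; the new methyl carbon is C2 and the new bond is C2–C3.

Step 6
Reactants: 8 4-[(1S,3S,6S)-6-(allyloxy)-3-bromo-2,2,6-trimethylcyclohexyl]butan-2-one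
Product: 10 4-[(1S,3S,6S)-6-(allyloxy)-3-bromo-2,2,6-trimethylcyclohexyl]-1-diazobutan-2-one, via trifluoroacetyl diketone 9 (not isolated)
Conditions: LiN(SiMe3)2, THF, −78 °C; CF3CO2CH2CF3; dilute HCl wash; then MsN3, Et3N, H2O, MeCN, rt
Reagents that add atoms: methanesulfonyl azide, CS(=O)(=O)N=[N+]=[N-]; 2,2,2-trifluoroethyl trifluoroacetate, FC(F)(F)COC(=O)C(F)(F)F (its CF3CO group stays in 9 only)
Why: Detrifluoroacetylative diazo transfer: kinetic deprotonation at the methyl group and trifluoroacetylation activate C2 alone, and the sulfonyl azide then delivers N2 with loss of the trifluoroacetyl group, so no diazomethane is needed.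

Step 7
Reactants: 10 4-[(1S,3S,6S)-6-(allyloxy)-3-bromo-2,2,6-trimethylcyclohexyl]-1-diazobutan-2-one
Product: 13 (2S,5aS,7S,9aS)-2-allyl-7-bromo-6,6,9a-trimethyloctahydro-1-benzoxepin-3(2H)-one (trans-fused), via copper carbenoid 11 (not isolated), via oxonium ylide 12 (not isolated)
Conditions: Cu(hfacac)2 (5 mol %), CH2Cl2, reflux, slow addition of 10 (final 0.01 M)
Reagents that add atoms: none
Why: Loss of N2 from 10 on the divalent copper complex Cu(hfacac)2 leaves the electrophilic carbenoid 11; a lone pair of the allyl ether oxygen adds to its carbon to give the cyclic ylide 12, and a concerted suprafacial [2,3]-shift (five-centre envelope transition state) passes the allyl group from O1 to C2 with transposition, its former terminal CH2 becoming C1′. The closest known reaction type is the copper-catalysed oxonium ylide formation and [2,3]-rearrangement of allyl ethers tethered to diazoketones, which gives 2-allyl cyclic ether 3-ones, oxepan-3-ones included. Ring B closes by O1–C2 bond formation (ether oxygen onto the carbenoid carbon); it is seven-membered because C3, C4, C5 and C5a separate C2 from C9a, and the diequatorial, gauche placement of O1 and C5 on the ring A chair keeps both ends within reach. C2 is the only new stereocentre and is controlled by the configuration the oxonium oxygen adopts: with the allyl group in the equatorial site of the forming ring, anti to C5a and on the face of the C9a methyl, the suprafacial shift sets it on that same face of C2, the same sense as the known trans selectivity relative to the ring-bound substituent (here C9) in five- and six-membered cases. The step needs ylide formation to win over insertion into the tertiary C5a–H bond and over cyclopropanation; the electron-poor hfacac ligands favour capture by the Lewis basic oxygen, and C5a–H is shielded by the quaternary C6 and C9a and deactivated by the β-oxygen. Since the allyl group ends 1,3-syn to the angular methyl across O1, this epimer cannot be assumed to be the thermodynamic one, so 13 is kept away from equilibrating base and carried on at once.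

Step 8
Reactants: 13 (2S,5aS,7S,9aS)-2-allyl-7-bromo-6,6,9a-trimethyloctahydro-1-benzoxepin-3(2H)-one
Product: 14 (2S,5aS,7S,9aS)-2-allyl-7-bromo-6,6,9a-trimethyl-2,5,5a,6,7,8,9,9a-octahydro-1-benzoxepin-3-yl trifluoromethanesulfonate
Conditions: 13 added to KN(SiMe3)2, THF, −78 °C; N-(5-chloropyridin-2-yl)triflimide, −78 °C; aq. NH4Cl
Reagents that add atoms: N-(5-chloropyridin-2-yl)bis(trifluoromethanesulfonimide), O=S(=O)(N(c1ccc(Cl)cn1)S(=O)(=O)C(F)(F)F)C(F)(F)F
Why: Kinetic enolisation with a bulky amide base takes a C4 proton rather than the hindered, alkoxy-flanked C2–H, and O-triflation at −78 °C fixes the future C3=C4 alkene and removes the means of epimerising C2.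

Step 9
Reactants: 14 (2S,5aS,7S,9aS)-2-allyl-7-bromo-6,6,9a-trimethyl-2,5,5a,6,7,8,9,9a-octahydro-1-benzoxepin-3-yl trifluoromethanesulfonate
Product: 15 (2S,5aS,7S,9aS)-7-bromo-6,6,9a-trimethyl-2-[(1E)-prop-1-en-1-yl]-2,5,5a,6,7,8,9,9a-octahydro-1-benzoxepin-3-yl trifluoromethanesulfonate
Conditions: RuHCl(CO)(PPh3)3 (5 mol %), toluene, 80 °C
Reagents that add atoms: none
Why: Ruthenium hydride-catalysed alkene isomerisation (hydrometalation, β-hydride elimination) moves the terminal double bond by one position and should stop there, because further migration needs insertion next to the hindered C2; the alkene geometry is of no consequence.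

Step 10
Reactants: 15 (2S,5aS,7S,9aS)-7-bromo-6,6,9a-trimethyl-2-[(1E)-prop-1-en-1-yl]-2,5,5a,6,7,8,9,9a-octahydro-1-benzoxepin-3-yl trifluoromethanesulfonate
Product: 17 (2S,5aS,7S,9aS)-7-bromo-2-(hydroxymethyl)-6,6,9a-trimethyl-2,5,5a,6,7,8,9,9a-octahydro-1-benzoxepin-3-yl trifluoromethanesulfonate, via aldehyde 16 (not isolated)
Conditions: O3, CH2Cl2–MeOH, −78 °C (Sudan red 7B end point); NaBH4, −78 → 0 °C
Reagents that add atoms: ozone, [O-][O+]=O
Why: Ozonolysis with reductive work-up: electrophilic ozone attacks the propenyl group much faster than the electron-poor enol triflate, and immediate borohydride reduction in the cold leaves the α-alkoxy aldehyde no time to epimerise at C2.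

Step 11
Reactants: 17 (2S,5aS,7S,9aS)-7-bromo-2-(hydroxymethyl)-6,6,9a-trimethyl-2,5,5a,6,7,8,9,9a-octahydro-1-benzoxepin-3-yl trifluoromethanesulfonate
Product: 18 [(2R,5aS,7S,9aS)-7-bromo-3,6,6,9a-tetramethyl-2,5,5a,6,7,8,9,9a-octahydro-1-benzoxepin-2-yl]methanol
Conditions: Me2Zn (3 equiv), Pd(PPh3)4 (5 mol %), THF, 0 °C → rt
Reagents that add atoms: dimethylzinc, C[Zn]C
Why: Negishi coupling: zerovalent palladium inserts into the alkenyl C–OTf bond but not into the hindered secondary alkyl bromide, and the hydroxyl group merely consumes one equivalent of Me2Zn as its zinc alkoxide.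

Step 12
Reactants: 18 [(2R,5aS,7S,9aS)-7-bromo-3,6,6,9a-tetramethyl-2,5,5a,6,7,8,9,9a-octahydro-1-benzoxepin-2-yl]methanol
Product: 19 palisadin B, (2R,5aS,7S,9aS)-7-bromo-2-(bromomethyl)-3,6,6,9a-tetramethyl-2,5,5a,6,7,8,9,9a-octahydro-1-benzoxepine
Conditions: CBr4, PPh3, CH2Cl2, 0 °C
Reagents that add atoms: carbon tetrabromide, BrC(Br)(Br)Br
Why: Appel reaction: bromide displaces the primary alkoxyphosphonium group by SN2 under neutral conditions and no stereocentre is touched.

Compound list
1 | geranyl bromide, (2E)-1-bromo-3,7-dimethylocta-2,6-diene | CC(C)=CCC/C(C)=C/CBr | starting material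
2 | tert-butyl acetate | CC(=O)OC(C)(C)C | starting material
3 | tert-butyl (4E)-5,9-dimethyldeca-4,8-dienoate | CC(C)=CCC/C(C)=C/CCC(=O)OC(C)(C)C | intermediate
4 | (4aS,6S,8aS)-6-bromo-5,5,8a-trimethyloctahydro-2H-chromen-2-one | O=C1CC[C@H]2C(C)(C)[C@@H](Br)CC[C@]2(C)O1 | intermediate
5 | 3-[(1S,3S,6S)-3-bromo-6-hydroxy-2,2,6-trimethylcyclohexyl]-1-(morpholin-4-yl)propan-1-one | O=C(N1CCOCC1)CC[C@H]2C(C)(C)[C@@H](Br)CC[C@]2(C)O | intermediate
6 | allyl bromide | C=CCBr | starting material
7 | 3-[(1S,3S,6S)-6-(allyloxy)-3-bromo-2,2,6-trimethylcyclohexyl]-1-(morpholin-4-yl)propan-1-one | O=C(N1CCOCC1)CC[C@H]2C(C)(C)[C@@H](Br)CC[C@]2(C)OCC=C | intermediate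
8 | 4-[(1S,3S,6S)-6-(allyloxy)-3-bromo-2,2,6-trimethylcyclohexyl]butan-2-one | CC(=O)CC[C@H]1C(C)(C)[C@@H](Br)CC[C@]1(C)OCC=C | intermediate
9 | 6-[(1S,3S,6S)-6-(allyloxy)-3-bromo-2,2,6-trimethylcyclohexyl]-1,1,1-trifluorohexane-2,4-dione | FC(F)(F)C(=O)CC(=O)CC[C@H]1C(C)(C)[C@@H](Br)CC[C@]1(C)OCC=C | intermediate
10 | 4-[(1S,3S,6S)-6-(allyloxy)-3-bromo-2,2,6-trimethylcyclohexyl]-1-diazobutan-2-one | [N-]=[N+]=CC(=O)CC[C@H]1C(C)(C)[C@@H](Br)CC[C@]1(C)OCC=C | intermediate
11 | copper carbenoid of 10 at C2 (hfacac ligands not drawn) | [Cu]=CC(=O)CC[C@H]1C(C)(C)[C@@H](Br)CC[C@]1(C)OCC=C | intermediate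
12 | seven-membered O-allyl oxonium ylide (O1 positive, C2 negative) | O=C1CC[C@H]2C(C)(C)[C@@H](Br)CC[C@]2(C)[O+](CC=C)[CH-]1 | intermediate
13 | (2S,5aS,7S,9aS)-2-allyl-7-bromo-6,6,9a-trimethyloctahydro-1-benzoxepin-3(2H)-one | O=C1CC[C@H]2C(C)(C)[C@@H](Br)CC[C@]2(C)O[C@H]1CC=C | intermediate
14 | (2S,5aS,7S,9aS)-2-allyl-7-bromo-6,6,9a-trimethyl-2,5,5a,6,7,8,9,9a-octahydro-1-benzoxepin-3-yl trifluoromethanesulfonate | O=S(=O)(OC1=CC[C@H]2C(C)(C)[C@@H](Br)CC[C@]2(C)O[C@H]1CC=C)C(F)(F)F | intermediate
15 | (2S,5aS,7S,9aS)-7-bromo-6,6,9a-trimethyl-2-[(1E)-prop-1-en-1-yl]-2,5,5a,6,7,8,9,9a-octahydro-1-benzoxepin-3-yl trifluoromethanesulfonate | O=S(=O)(OC1=CC[C@H]2C(C)(C)[C@@H](Br)CC[C@]2(C)O[C@H]1/C=C/C)C(F)(F)F | intermediate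
16 | (2R,5aS,7S,9aS)-7-bromo-2-formyl-6,6,9a-trimethyl-2,5,5a,6,7,8,9,9a-octahydro-1-benzoxepin-3-yl trifluoromethanesulfonate | O=S(=O)(OC1=CC[C@H]2C(C)(C)[C@@H](Br)CC[C@]2(C)O[C@H]1C=O)C(F)(F)F | intermediate
17 | (2S,5aS,7S,9aS)-7-bromo-2-(hydroxymethyl)-6,6,9a-trimethyl-2,5,5a,6,7,8,9,9a-octahydro-1-benzoxepin-3-yl trifluoromethanesulfonate | O=S(=O)(OC1=CC[C@H]2C(C)(C)[C@@H](Br)CC[C@]2(C)O[C@H]1CO)C(F)(F)F | intermediate
18 | [(2R,5aS,7S,9aS)-7-bromo-3,6,6,9a-tetramethyl-2,5,5a,6,7,8,9,9a-octahydro-1-benzoxepin-2-yl]methanol | CC1=CC[C@H]2C(C)(C)[C@@H](Br)CC[C@]2(C)O[C@H]1CO | intermediate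
19 | palisadin B | CC1=CC[C@H]2C(C)(C)[C@@H](Br)CC[C@]2(C)O[C@H]1CBr | target

Total step count: 12. Longest linear sequence: 12 steps (1 → 19); the route is fully linear.

Steps most likely to fail

1. Step 2 (the labelled step).
- What may go wrong: weak facial discrimination in the bromine transfer; bromine exchange between alkenes before ring closure; attack on the inner alkene; proton loss from the C9a cation before the ester oxygen closes.
- Fallback, known chemistry, from 3 back to 4: racemic cyclisation followed by classical resolution. Treatment of 3 with Et2SBr·SbCl5Br in MeNO2 at −25 °C should give the racemic trans-bromolactone F1. Aminolysis with (S)-1-phenylethylamine and AlMe3 turns it into two diastereomeric hydroxy amides, the (1S,3S,6S) amide F2 and the (1R,3R,6R) amide F3. These are separated by crystallisation or chromatography. Heating F2 with 2 M H2SO4 in dioxane relactonises it to 4.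

2. Step 7 (key step).
- What may go wrong: insertion of the carbenoid into the tertiary C5a–H bond; heterolysis of the C9a–O bond of the tertiary oxonium before the shift; engagement of the other oxygen lone pair, which would put the allyl group on the wrong face of C2.
- Fallback, from 4 back to 13: O1–C2 is made by O–H insertion and C2 is set by protonation.
  - The lithium enolate of allyl acetate opens 4 to the hydroxy β-keto ester F4.
  - Regitz diazo transfer (p-ABSA, Et3N, MeCN) gives the diazo keto ester F5.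
  - Rh2(OAc)4 in refluxing CH2Cl2 closes ring B by insertion into the tertiary O–H bond, giving the oxepanone carboxylate F6.
  - C-allylation with 6 (K2CO3, acetone) gives the quaternary keto ester F7.
  - Pd(PPh3)4 with HCO2H and Et3N removes the allyl ester. Decarboxylation and protonation of the enol from the face opposite the angular methyl should then give 13.

3. Step 4.
- What may go wrong: slow alkylation of the hindered tertiary alkoxide, which leaves time for transannular displacement of the C7 bromide by the alkoxide or for return to the lactone.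
- Fallback, from 4 back to 10: no alkoxide and no acyl group are present during etherification.
  - LiBH4 (THF–MeOH) reduces 4 to the diol F8.
  - TBDPSCl and imidazole give the primary silyl ether F9.
  - Allyl 2,2,2-trichloroacetimidate with catalytic TfOH (cyclohexane–CH2Cl2, 0 °C) allylates the tertiary alcohol under acid catalysis to the allyl silyl ether F10.
  - Bu4NF frees the primary alcohol F11.
  - TEMPO and PhI(OAc)2 in MeCN–H2O give the carboxylic acid F12.
  - Isobutyl chloroformate and Et3N form the mixed anhydride F13, which with CH2N2 in Et2O gives 10.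

Further compounds
F1 | step 2 | racemic trans-bromolactone (4 plus its mirror image; the mirror image is drawn) | O=C1CC[C@@H]2C(C)(C)[C@H](Br)CC[C@@]2(C)O1
F2 | step 2 | 3-[(1S,3S,6S)-3-bromo-6-hydroxy-2,2,6-trimethylcyclohexyl]-N-[(1S)-1-phenylethyl]propanamide | O=C(N[C@@H](C)c1ccccc1)CC[C@H]2C(C)(C)[C@@H](Br)CC[C@]2(C)O
F3 | step 2 | 3-[(1R,3R,6R)-3-bromo-6-hydroxy-2,2,6-trimethylcyclohexyl]-N-[(1S)-1-phenylethyl]propanamide | O=C(N[C@@H](C)c1ccccc1)CC[C@@H]2C(C)(C)[C@H](Br)CC[C@@]2(C)O
F4 | step 7 | allyl 5-[(1S,3S,6S)-3-bromo-6-hydroxy-2,2,6-trimethylcyclohexyl]-3-oxopentanoate | C=CCOC(=O)CC(=O)CC[C@H]1C(C)(C)[C@@H](Br)CC[C@]1(C)O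
F5 | step 7 | allyl 5-[(1S,3S,6S)-3-bromo-6-hydroxy-2,2,6-trimethylcyclohexyl]-2-diazo-3-oxopentanoate | C=CCOC(=O)C(=[N+]=[N-])C(=O)CC[C@H]1C(C)(C)[C@@H](Br)CC[C@]1(C)O
F6 | step 7 | allyl (5aS,7S,9aS)-7-bromo-6,6,9a-trimethyl-3-oxodecahydro-1-benzoxepine-2-carboxylate (C2 labile) | O=C1CC[C@H]2C(C)(C)[C@@H](Br)CC[C@]2(C)OC1C(=O)OCC=C
F7 | step 7 | allyl (5aS,7S,9aS)-2-allyl-7-bromo-6,6,9a-trimethyl-3-oxodecahydro-1-benzoxepine-2-carboxylate (C2 configuration immaterial) | O=C1CC[C@H]2C(C)(C)[C@@H](Br)CC[C@]2(C)OC1(CC=C)C(=O)OCC=C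
F8 | step 4 | 3-[(1S,3S,6S)-3-bromo-6-hydroxy-2,2,6-trimethylcyclohexyl]propan-1-ol | OCCC[C@H]1C(C)(C)[C@@H](Br)CC[C@]1(C)O
F9 | step 4 | (1S,2S,4S)-4-bromo-2-{3-[(tert-butyldiphenylsilyl)oxy]propyl}-1,3,3-trimethylcyclohexan-1-ol | CC(C)(C)[Si](c1ccccc1)(c1ccccc1)OCCC[C@H]2C(C)(C)[C@@H](Br)CC[C@]2(C)O
F10 | step 4 | {3-[(1S,3S,6S)-6-(allyloxy)-3-bromo-2,2,6-trimethylcyclohexyl]propoxy}(tert-butyl)diphenylsilane | CC(C)(C)[Si](c1ccccc1)(c1ccccc1)OCCC[C@H]2C(C)(C)[C@@H](Br)CC[C@]2(C)OCC=C
F11 | step 4 | 3-[(1S,3S,6S)-6-(allyloxy)-3-bromo-2,2,6-trimethylcyclohexyl]propan-1-ol | OCCC[C@H]1C(C)(C)[C@@H](Br)CC[C@]1(C)OCC=C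
F12 | step 4 | 3-[(1S,3S,6S)-6-(allyloxy)-3-bromo-2,2,6-trimethylcyclohexyl]propanoic acid | OC(=O)CC[C@H]1C(C)(C)[C@@H](Br)CC[C@]1(C)OCC=C
F13 | step 4 | isobutyl carbonic anhydride of F12 | CC(C)COC(=O)OC(=O)CC[C@H]1C(C)(C)[C@@H](Br)CC[C@]1(C)OCC=C
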